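Conventions used throughout: ring atoms keep the numbers of the target (C1, C2, C3, C3a, C4–C7, C7a); C8 is the carboxyl carbon and C1'–C4' the side chain. β is the face of the five-membered ring that carries the C3a–C4 bond (H7a is also β); α is the other face. TBS = tert-butyldimethylsilyl. The SMILES strings in the compound list fix all configurations.

## The problem

The target is a trans-fused hexahydroinden-2-one: a cyclopentanone (C1, C2, C3, C3a, C7a) shares the C3a–C7a bond with a cyclohexene (C3a, C4=C5, C6, C7, C7a). Its six stereocentres are contiguous: C1 (ethyl), C3 (methyl), C3a and C7a (trans fusion), and the adjacent quaternary carbons C6 (ethyl, dienyl chain) and C7 (ethyl, CO2H). C1 and C3 flank the ketone and can be set by equilibration. The real tasks are therefore the absolute configuration of C3a/C7a and the relay of that information to C6 and C7, which carry no hydrogen. The (1E,3E)-2-ethyl-4-phenylbuta-1,3-dienyl chain will not survive ozone or strong acid. The acid on C7 lies between two fully substituted carbons and could not be freed from a simple ester without forcing conditions. The ketone must be masked whenever a hydride or carbon nucleophile is used.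

Two features of the structure open a short route. First, the fully substituted cyclopentanone is a bicyclo[2.2.1]heptan-7-one with its two-carbon bridge cut. C2 is the one-carbon bridge, C1 and C3 are the bridgeheads, and C3a and C7a are the former dienophile carbons, whose trans relation is that of an E-alkene. A –C(CH3)=CH– bridge holds exactly the carbons of the C1 ethyl and C3 methyl groups. Second, C7 is the α-carbon of an acid and C6 is allylic to C4=C5, so C6–C7 is the bond a Claisen rearrangement forms from an ester whose oxygen sits on C4.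

## Retrosynthesis

**39 to 37.** No skeletal bond is cut. The ketone goes back to its dioxolane and C3 to its β-epimer. The cycloaddition delivers C3 cis to C4, and that cis methyl group is needed later to control C4. Because C3 is α to the ketone and the target has every vicinal pair trans, hydrolysis and equilibration can be the last operation. The forward step must free the ketone without letting the acid add to an alkene.

**37 to 34 and 35.** The C2'–C3' bond is cut. The diene is made last because it would not survive ozonolysis or the heating of the Claisen step. The but-1-ynyl group of 34 is a slim, inert placeholder for C1' and C2'. Olefination at a carbonyl on C6 would have to work between two quaternary carbons and was rejected. The forward step needs syn hydrometalation with the metal on C2', away from C6, and coupling with retention.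

**34 to 31.** The C6–C7 bond is cut by an Ireland–Claisen transform. This is the one disconnection that joins two fully substituted carbons intramolecularly and transfers chirality to both. Alkylation or conjugate addition at C6 or C7 would be intermolecular, hindered and uncontrolled. Lactone 31 has no quaternary carbon stereocentre. The forward reaction requires the alkenyl group on C4 to be α, the ethyl group on C6 to be cis to C4, and a boat-like transition state within reach of the trans-fused ring.

**31 to 30 to 28.** The C7 ethyl group comes off as an enolate alkylation; its configuration is irrelevant because C7 is re-enolised. The lactone C8–O bond is opened to diol 28, whose primary alcohol is the end of the dienophile chain.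

**28 and 27 to 26 to 24 to 20 and 23.** The sp2 C6–ethyl bond is cut (cross-coupling of iodide 26), then C4–C5 (acetylide 23 onto ketone 20). A trisubstituted alkene carrying ethyl and butynyl cannot be made selectively by olefination. Alkoxide-directed trans-hydroalumination of diynol 24 fixes the geometry from the position of the oxygen. C4 is set in the addition to 20, where the cis methyl group on C3 differentiates the two faces.

**20 to 19 to 17 to 15.** The methyl ketone comes from the N-methoxy-N-methylamide. The C3 methyl and C1 ethyl groups come from formyl and acetyl by deoxygenation, and these from the etheno bridge of norbornene 15 by ozonolysis. The amide is chosen because it is inert to ozone, sulfonylhydrazide and borane and still gives the ketone in one step.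

**15 to 13 to 11.** The auxiliary is exchanged for the amide through the acid.

**11 to 10 and 3.** The C3–C3a and C1–C7a bonds are cut in a Diels–Alder transform. This removes the five-membered ring and four stereocentres at once and leaves an achiral diene and an E-enoyl imide whose auxiliary sets the absolute configuration.

**Building blocks.** Imide 10 comes from acid 7, ester 6, aldehyde 4, phosphonate 5 and auxiliary 8. Diene 3 comes from dibromoketal 2 and ketone 1. Diyne 23 comes from dichloride 21.

## Roads not taken

**Alternative 1:** Favorskii-type contraction. The cut is C7–C7a, with the carboxyl carbon returned to a seven-membered ring. In the forward step, base attacks the ring carbonyl of α-bromo ketone A1 and the C7a–carbonyl bond shifts to the bromine-bearing C7, giving acid A2.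
- Merits: C7 and its carboxyl group are created stereospecifically in the last skeletal step. A2 is one coupling from the target and differs from 34 of the chosen route only in the free ketone and the C3 configuration, so its endgame is at least as short.
- Weak points: A1 already holds quaternary C6 next to a fully substituted α-bromo carbon inside a cycloheptenone, so the hard problem is moved and not solved. Enolisation towards C7a opens the cyclopropanone pathway, which can scramble C7a and the direction of ring opening. The carbonyl to be attacked lies between two hindered carbons.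
- Comparison: the chosen plan must set against A2's short endgame a ketal and a late epimerisation. In return it reaches its rearrangement substrate 31 from simple pieces with every stereocentre accounted for, which cannot be said of A1.

**Alternative 2:** Three-component coupling. The cuts are C3a–C4 and C3–CH3 on silyloxy enone A3. In the forward step an isopropenyl group adds to the β-carbon anti to the silyloxy group and the enolate is methylated trans, giving A4.
- Merits: three contiguous centres of the five-membered ring form in one operation from a readily available enantiopure enone. C3 arrives in its final configuration, and the isopropenyl group already is C4, its methyl group and C5. For the cyclopentanone this road is shorter and better controlled than the chosen one, with no ozonolysis, deoxygenation or late epimerisation.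
- Weak points: the silyloxy carbon of A4 is C7a, and C7 must arrive on the face the oxygen occupies, so an elimination and a second conjugate addition are needed. More seriously, C4 arrives as an alkene carbon and not as a carbinol. There is then no oxygen on C4 to tether a rearrangement, and the C6–C7 quaternary pair would have to be made without relay from C3a/C7a.
- Comparison: the chosen plan has a longer cyclopentane synthesis. What it sets against that is the carboxyl-level C4 delivered by the dienophile, which becomes the carbinol that carries the Claisen step.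

**Alternative 3:** Anhydride cycloaddition. The cuts are C5–C6 and C7–C7a. In the forward step 2,3-diethylmaleic anhydride A5 and buta-1,3-diene A6 combine to the meso anhydride A7, which is then desymmetrised.
- Merits: both quaternary carbons and the cis relation of the two ethyl groups are made in the first step from cheap materials. Enantioselective opening of the anhydride would set the absolute configuration and distinguish the carboxyl that stays from the one that becomes C1'. For the quaternary pair this is better than the chosen plan, which forms them late through a congested transition state.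
- Weak points: a tetrasubstituted dienophile reacts sluggishly. The alkene of A7 lies between the future C3a and C4. The five-membered ring, the C4 methyl group, the shift of the double bond to C4=C5 and the trans fusion must then be grafted onto a symmetric cyclohexene, with only its conformational bias to relate C3a/C7a to C6/C7.
- Comparison: the chosen plan reverses the order. It makes the easily controlled cyclopentane first and uses it, through C4, to set C6 and C7.

Key step: step 6

Assumption: the C3 methyl group of the target occupies the thermodynamically preferred position (trans to C4, all vicinal pairs trans), so base equilibration of the 3β-methyl ketone leads to the target.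

## Route

Step 1
Reactants: 1 3-methylcyclopentanone (racemic)
Product: 2 6,9-dibromo-7-methyl-1,4-dioxaspiro[4.4]nonane (mixture of diastereomers)
Conditions: Br2 (2.1 equiv), ethylene glycol, 15–25 °C
Reagents that add atoms: bromine, BrBr; ethylene glycol, OCCO
Why: Bromination of a ketone in ethylene glycol gives the α-bromo ketal directly through the enol ether; the second bromine enters at the other α-carbon because the first one deactivates its own side. All diastereomers converge in step 2.

Step 2
Reactants: 2 6,9-dibromo-7-methyl-1,4-dioxaspiro[4.4]nonane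
Product: 3 7-methyl-1,4-dioxaspiro[4.4]nona-6,8-diene
Conditions: KOtBu (3 equiv), THF, −20 to 0 °C; cold pentane/water work-up; dried cold solution used at once
Reagents that add atoms: none
Why: Double dehydrobromination; each bromide has β-hydrogens on one side only (the ketal carbon has none), so the diene regiochemistry is unambiguous. This is the standard entry to cyclopentadienone ketals, which are kept cold because they dimerise.

Step 3
Reactants: 4 3-(tert-butyldimethylsilyloxy)propanal; 5 triethyl phosphonoacetate
Product: 6 ethyl (E)-5-(tert-butyldimethylsilyloxy)pent-2-enoate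
Conditions: LiCl, DBU, MeCN, 0 °C to rt
Reagents that add atoms: none
Why: Horner–Wadsworth–Emmons olefination with a stabilised phosphonate is E-selective; the mild amine base avoids β-elimination of the silyloxy group from the aldehyde.

Step 4
Reactants: 6 ethyl (E)-5-(tert-butyldimethylsilyloxy)pent-2-enoate
Product: 7 (E)-5-(tert-butyldimethylsilyloxy)pent-2-enoic acid
Conditions: LiOH·H2O, THF/MeOH/H2O, rt; 1 M HCl to pH 4 at 0 °C
Reagents that add atoms: lithium hydroxide, [Li+].[OH-]
Why: Saponification; the primary silyl ether and the E-alkene are stable to aqueous LiOH at room temperature.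

Step 5
Reactants: 7 (E)-5-(tert-butyldimethylsilyloxy)pent-2-enoic acid; 8 (S)-4-benzyl-1,3-oxazolidin-2-one
Product: 10 (S)-4-benzyl-3-[(E)-5-(tert-butyldimethylsilyloxy)pent-2-enoyl]-1,3-oxazolidin-2-one, via mixed pivalic anhydride 9 (not isolated)
Conditions: tBuCOCl, Et3N, THF, −20 °C; then 8, LiCl, −20 °C to rt
Reagents that add atoms: none
Why: N-Acylation of the oxazolidinone through the mixed anhydride; attack occurs at the less hindered enoyl carbonyl and the mild conditions leave the E-alkene untouched.

Step 6
Reactants: 10 (S)-4-benzyl-3-[(E)-5-(tert-butyldimethylsilyloxy)pent-2-enoyl]-1,3-oxazolidin-2-one; 3 7-methyl-1,4-dioxaspiro[4.4]nona-6,8-diene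
Product: 11 (S)-4-benzyl-3-{[3-exo-(2-TBSO-ethyl)-5-methyl-7,7-ethylenedioxybicyclo[2.2.1]hept-5-en-2-endo-yl]carbonyl}-1,3-oxazolidin-2-one
Conditions: Et2AlCl (1.6 equiv), CH2Cl2, −78 °C; 3 (3 equiv) added as a cold CH2Cl2 solution; aq. potassium sodium tartrate
Reagents that add atoms: none
Why: Concerted, asynchronous normal-demand [4+2] cycloaddition between the electron-rich cyclopentadienone ketal and the imide, which Et2AlCl holds as a cationic, bidentate, s-cis aluminium chelate. The closest known reaction types are the Lewis-acid-promoted Diels–Alder reaction of N-enoyl oxazolidinones with cyclopentadienes and the Diels–Alder reaction of cyclopentadienone ketals with enoates. The five-membered ring (C1, C2, C3, C3a, C7a) is closed by suprafacial formation of C3–C3a and C1–C7a across the diene termini, with the ketal carbon becoming C2. C3a and C7a are set in absolute terms by the auxiliary: its benzyl group covers the Cα-re face of the chelate, so the diene adds to the Cα-si face. Their trans relation follows from the E geometry of the dienophile. The bridgehead centres C1 and C3 follow from the endo transition state (acyl group under the diene), which places the etheno bridge cis to the acyl group. The step needs regioselectivity, and the 2-methyl group secures it: the diene terminus next to the methyl-bearing carbon has the larger HOMO coefficient and bonds to the β-carbon of the enoyl group, so the acyl-bearing carbon ends next to the unsubstituted alkene carbon. A minor exo adduct, if formed, should be separable here or at 13.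

Step 7
Reactants: 11 (S)-4-benzyl-3-{[3-exo-(2-TBSO-ethyl)-5-methyl-7,7-ethylenedioxybicyclo[2.2.1]hept-5-en-2-endo-yl]carbonyl}-1,3-oxazolidin-2-one
Product: 13 3-exo-(2-TBSO-ethyl)-5-methyl-7,7-ethylenedioxybicyclo[2.2.1]hept-5-ene-2-endo-carboxylic acid, via peroxy acid 12 (not isolated)
Conditions: LiOH, 30% H2O2, THF/H2O, 0 °C; Na2SO3; 1 M HCl to pH 4 at 0 °C
Reagents that add atoms: hydrogen peroxide, OO
Why: Hydroperoxide attacks the exocyclic imide carbonyl selectively even for hindered acyl groups; the peracid is reduced by sulfite and the auxiliary is recovered. The unactivated norbornene alkene is not epoxidised under these basic conditions.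

Step 8
Reactants: 13 3-exo-(2-TBSO-ethyl)-5-methyl-7,7-ethylenedioxybicyclo[2.2.1]hept-5-ene-2-endo-carboxylic acid
Product: 15 N-methoxy-N-methyl-3-exo-(2-TBSO-ethyl)-5-methyl-7,7-ethylenedioxybicyclo[2.2.1]hept-5-ene-2-endo-carboxamide, via acyl imidazole 14 (not isolated)
Conditions: 1,1'-carbonyldiimidazole, CH2Cl2, rt; MeNHOMe·HCl, rt
Reagents that add atoms: N,O-dimethylhydroxylamine hydrochloride, CNOC.Cl
Why: Standard amide formation through the acyl imidazole under neutral conditions that spare the ketal and silyl ether; no epimerisable centre is put at risk.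

Step 9
Reactants: 15 N-methoxy-N-methyl-3-exo-(2-TBSO-ethyl)-5-methyl-7,7-ethylenedioxybicyclo[2.2.1]hept-5-ene-2-endo-carboxamide
Product: 17 1β-acetyl-3β-formyl-7aα-(2-TBSO-ethyl)-2,2-ethylenedioxycyclopentane-3aβ-carboxylic acid N-methoxy-N-methylamide, via secondary ozonide 16 (not isolated)
Conditions: O3, CH2Cl2, −78 °C, to the first faint blue; PPh3, −78 °C to rt
Reagents that add atoms: ozone, [O-][O+]=O
Why: Ozonolysis of the strained trisubstituted alkene, the only π-bond reactive towards ozone, with neutral reductive work-up; it leaves one carbon (CHO) on C3 and two (COCH3) on C1, both β, without touching the four ring stereocentres.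

Step 10
Reactants: 17 1β-acetyl-3β-formyl-7aα-(2-TBSO-ethyl)-2,2-ethylenedioxycyclopentane-3aβ-carboxylic acid N-methoxy-N-methylamide
Product: 19 1β-ethyl-3β-methyl-7aα-(2-TBSO-ethyl)-2,2-ethylenedioxycyclopentane-3aβ-carboxylic acid N-methoxy-N-methylamide, via bis(p-toluenesulfonylhydrazone) 18 (not isolated)
Conditions: TsNHNH2 (2.2 equiv), EtOH/THF, rt; then catecholborane, CHCl3, 0 °C; NaOAc·3H2O, 60 °C
Reagents that add atoms: none
Why: Reduction of tosylhydrazones by catecholborane, then loss of sulfinate and N2, is a mild relative of the Wolff–Kishner reduction that turns C=O into CH2 without strong base. The β-ketal oxygens are therefore not eliminated and C3 is not epimerised. The N-methoxy-N-methylamide reacts neither with the hydrazide nor with the borane.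

Step 11
Reactants: 19 1β-ethyl-3β-methyl-7aα-(2-TBSO-ethyl)-2,2-ethylenedioxycyclopentane-3aβ-carboxylic acid N-methoxy-N-methylamide
Product: 20 3aβ-acetyl-1β-ethyl-3β-methyl-7aα-(2-TBSO-ethyl)-2,2-ethylenedioxycyclopentane
Conditions: MeMgBr, THF, 0 °C; aq. NH4Cl
Reagents that add atoms: methylmagnesium bromide, C[Mg]Br
Why: Weinreb ketone synthesis; the magnesium chelate of the tetrahedral adduct survives until work-up, so addition stops at the methyl ketone.

Step 12
Reactants: 21 1,4-dichlorobut-2-yne
Product: 23 hexa-1,3-diyne, via sodium buta-1,3-diyn-1-ide 22 (not isolated)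
Conditions: NaNH2 (3 equiv), liq. NH3, −40 °C; EtBr, −40 °C; extracted into THF and used as a solution
Reagents that add atoms: bromoethane, CCBr
Why: Double dehydrochlorination gives the diacetylide, which is mono-alkylated by the primary bromide; this is the established preparation of 1-alkyl-buta-1,3-diynes.

Step 13
Reactants: 20 3aβ-acetyl-1β-ethyl-3β-methyl-7aα-(2-TBSO-ethyl)-2,2-ethylenedioxycyclopentane; 23 hexa-1,3-diyne
Product: 24 2-[1β-ethyl-3β-methyl-7aα-(2-TBSO-ethyl)-2,2-ethylenedioxycyclopent-3aβ-yl]octa-3,5-diyn-2-ol (C4 configuration as in the SMILES)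
Conditions: 23, n-BuLi, THF, −78 °C; CeCl3, −78 °C; then 20, −78 °C
Reagents that add atoms: none
Why: 1,2-Addition of an alkynylcerium reagent, which suppresses enolisation of the methyl ketone. C4 should be set by open-chain 1,2-induction: the C3 branch, made the larger one by its cis methyl group, lies anti to the nucleophile, which enters past H7a. This gives the epimer whose unsaturated chain becomes α in lactone 30.

Step 14
Reactants: 24 2-[1β-ethyl-3β-methyl-7aα-(2-TBSO-ethyl)-2,2-ethylenedioxycyclopent-3aβ-yl]octa-3,5-diyn-2-ol
Product: 26 (Z)-2-[1β-ethyl-3β-methyl-7aα-(2-TBSO-ethyl)-2,2-ethylenedioxycyclopent-3aβ-yl]-4-iodooct-3-en-5-yn-2-ol, via cyclic alkenylalanate 25 (not isolated)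
Conditions: NaAlH2(OCH2CH2OMe)2, THF, 0 °C to rt; EtOAc; I2, −78 to 0 °C; aq. Na2S2O3
Reagents that add atoms: iodine, II
Why: Alkoxide-directed trans-hydroalumination of the propargylic triple bond delivers hydride to C5 and aluminium to C6 inside a five-membered ring; the remote triple bond is not directed and stays. Iodine replaces aluminium with retention, so iodine is cis and the butynyl group trans to C4.

Step 15
Reactants: 26 (Z)-2-[1β-ethyl-3β-methyl-7aα-(2-TBSO-ethyl)-2,2-ethylenedioxycyclopent-3aβ-yl]-4-iodooct-3-en-5-yn-2-ol
Product: 27 (E)-2-[1β-ethyl-3β-methyl-7aα-(2-TBSO-ethyl)-2,2-ethylenedioxycyclopent-3aβ-yl]-4-ethyloct-3-en-5-yn-2-ol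
Conditions: Et2Zn (3 equiv), Pd(dppf)Cl2 (5 mol%), THF, 50 °C
Reagents that add atoms: diethylzinc, CC[Zn]CC
Why: Negishi coupling of an alkenyl iodide proceeds with retention, so the ethyl group ends cis to C4 and the butynyl group trans, the geometry that step 19 turns into the C6 configuration. The wide-bite-angle diphosphine suppresses β-hydride elimination from the ethylpalladium intermediate; the free tertiary alcohol is tolerated as its zinc alkoxide.

Step 16
Reactants: 27 (E)-2-[1β-ethyl-3β-methyl-7aα-(2-TBSO-ethyl)-2,2-ethylenedioxycyclopent-3aβ-yl]-4-ethyloct-3-en-5-yn-2-ol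
Product: 28 (E)-2-[1β-ethyl-7aα-(2-hydroxyethyl)-3β-methyl-2,2-ethylenedioxycyclopent-3aβ-yl]-4-ethyloct-3-en-5-yn-2-ol
Conditions: Bu4NF, THF, 0 °C to rt
Reagents that add atoms: none
Why: Fluoride cleavage of the primary silyl ether under non-acidic conditions that leave the tertiary allylic alcohol and the ketal intact.

Step 17
Reactants: 28 (E)-2-[1β-ethyl-7aα-(2-hydroxyethyl)-3β-methyl-2,2-ethylenedioxycyclopent-3aβ-yl]-4-ethyloct-3-en-5-yn-2-ol
Product: 30 δ-lactone (C8 to O on C4) with 4β-methyl and 4α-[(E)-2-ethylhex-1-en-3-yn-1-yl] groups trans-fused at C3a–C7a to the 1β-ethyl-3β-methyl-2,2-ethylenedioxycyclopentane, via lactol 29 (not isolated)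
Conditions: TEMPO (0.2 equiv), PhI(OAc)2 (2.5 equiv), CH2Cl2, rt
Reagents that add atoms: none
Why: Oxoammonium oxidation takes the primary alcohol to the aldehyde, which closes onto the tertiary hydroxyl; the six-membered lactol is oxidised further to the lactone. The tertiary alcohol cannot be oxidised and needs no activation, which avoids ionising the allylic C4–O bond.

Step 18
Reactants: 30 δ-lactone with 4β-methyl and 4α-[(E)-2-ethylhex-1-en-3-yn-1-yl] groups
Product: 31 7-ethyl derivative of lactone 30 (either or both C7 epimers)
Conditions: LiN(iPr)2, THF, −78 °C; EtI, DMPU, −78 to −40 °C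
Reagents that add atoms: iodoethane, CCI
Why: Alkylation of the lactone lithium enolate at its only α-carbon; the lithium enolate does not rearrange at these temperatures, and the C7 configuration is erased in step 19.

Step 19
Reactants: 31 7-ethyl derivative of lactone 30
Product: 34 6β-(but-1-yn-1-yl)-1β,6α,7α-triethyl-3β,4-dimethyl-2,2-ethylenedioxy-2,3,3a,6,7,7a-hexahydro-1H-indene-7β-carboxylic acid (3aα-H and 7aβ-H), via trimethylsilyl ketene acetal 32 (not isolated), via trimethylsilyl ester 33 (not isolated)
Conditions: LiN(iPr)2, THF, −78 °C; Me3SiCl/Et3N, −78 °C to rt; toluene, 105 °C; dilute aq. citric acid/THF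
Reagents that add atoms: none
Why: Ireland–Claisen rearrangement of a lactone silyl ketene acetal; the ring fixes the ketene acetal geometry and forces a boat-like transition state. Only the α-alkenyl group on C4 can reach C7 in the trans-fused ring (lactone boat with O and C7a as prows), so C6 bonds to the face of C7 anti to H7a, giving 7α-ethyl and 7β-carboxyl. The alkene geometry places butynyl β and ethyl α on C6. The C4 stereocentre is consumed as C4=C5 forms.

Step 20
Reactants: 34 6β-(but-1-yn-1-yl)-1β,6α,7α-triethyl-3β,4-dimethyl-2,2-ethylenedioxy-2,3,3a,6,7,7a-hexahydro-1H-indene-7β-carboxylic acid; 35 (E)-(2-bromovinyl)benzene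
Product: 37 1β,6α,7α-triethyl-6β-[(1E,3E)-2-ethyl-4-phenylbuta-1,3-dien-1-yl]-3β,4-dimethyl-2,2-ethylenedioxy-2,3,3a,6,7,7a-hexahydro-1H-indene-7β-carboxylic acid, via alkenylzirconocene chloride 36 (not isolated)
Conditions: Cp2Zr(H)Cl (3 equiv), THF, rt to 45 °C; then ZnCl2, 35, Pd(PPh3)4 (5 mol%), rt to 45 °C; pH 4 buffer
Reagents that add atoms: none
Why: Syn hydrozirconation places zirconium on C2', the alkyne carbon remote from quaternary C6, after one equivalent has converted the acid into its zirconium carboxylate. Transmetalation to zinc and Negishi coupling with zerovalent palladium retain both alkene geometries, giving the 1'E,3'E diene. The trisubstituted ring alkene and the ketal are inert to the hydride.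

Step 21
Reactants: 37 1β,6α,7α-triethyl-6β-[(1E,3E)-2-ethyl-4-phenylbuta-1,3-dien-1-yl]-3β,4-dimethyl-2,2-ethylenedioxy-2,3,3a,6,7,7a-hexahydro-1H-indene-7β-carboxylic acid
Product: 39 1β,6α,7α-triethyl-6β-[(1E,3E)-2-ethyl-4-phenylbuta-1,3-dien-1-yl]-3α,4-dimethyl-2-oxo-2,3,3a,6,7,7a-hexahydro-1H-indene-7β-carboxylic acid (CNP0134269.1), via 3β-methyl keto acid 38 (not isolated)
Conditions: 1 M HCl, THF, 40 °C; then NaOH, MeOH/H2O (pH 12), rt; HCl to pH 3
Reagents that add atoms: water, O
Why: Acid hydrolysis of the dioxolane frees the ketone. Enolate equilibration at C3, the only centre that is both epimerisable and cis to a vicinal substituent, should then move the methyl group trans to C4. C1 is already trans to C7 and the other four centres cannot enolise.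

## Compound list

1 | 3-methylcyclopentanone (racemic) | CC1CCC(=O)C1 | starting material
2 | 6,9-dibromo-7-methyl-1,4-dioxaspiro[4.4]nonane (diastereomer mixture) | CC1CC(Br)C2(OCCO2)C1Br | intermediate
3 | 7-methyl-1,4-dioxaspiro[4.4]nona-6,8-diene | CC1=CC2(OCCO2)C=C1 | intermediate
4 | 3-(tert-butyldimethylsilyloxy)propanal | CC(C)(C)[Si](C)(C)OCCC=O | starting material
5 | triethyl phosphonoacetate | CCOC(=O)CP(=O)(OCC)OCC | starting material
6 | ethyl (E)-5-(tert-butyldimethylsilyloxy)pent-2-enoate | CCOC(=O)/C=C/CCO[Si](C)(C)C(C)(C)C | intermediate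
7 | (E)-5-(tert-butyldimethylsilyloxy)pent-2-enoic acid | OC(=O)/C=C/CCO[Si](C)(C)C(C)(C)C | intermediate
8 | (S)-4-benzyl-1,3-oxazolidin-2-one | O=C1N[C@@H](Cc2ccccc2)CO1 | starting material
9 | mixed pivalic anhydride of 7 | CC(C)(C)C(=O)OC(=O)/C=C/CCO[Si](C)(C)C(C)(C)C | intermediate (not isolated)
10 | (S)-4-benzyl-3-[(E)-5-(tert-butyldimethylsilyloxy)pent-2-enoyl]-1,3-oxazolidin-2-one | O=C(/C=C/CCO[Si](C)(C)C(C)(C)C)N1[C@@H](Cc2ccccc2)COC1=O | intermediate
11 | endo cycloadduct: (S)-4-benzyl-3-{[3-exo-(2-TBSO-ethyl)-5-methyl-7,7-ethylenedioxybicyclo[2.2.1]hept-5-en-2-endo-yl]carbonyl}-1,3-oxazolidin-2-one (norbornene C2 = C3a, C3 = C7a) | O=C(N1[C@@H](Cc2ccccc2)COC1=O)[C@@H]1[C@@H](CCO[Si](C)(C)C(C)(C)C)[C@@H]2C(C)=C[C@H]1C23OCCO3 | intermediate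
12 | peroxy acid corresponding to 13 | OOC(=O)[C@@H]1[C@@H](CCO[Si](C)(C)C(C)(C)C)[C@@H]2C(C)=C[C@H]1C23OCCO3 | intermediate (not isolated)
13 | 3-exo-(2-TBSO-ethyl)-5-methyl-7,7-ethylenedioxybicyclo[2.2.1]hept-5-ene-2-endo-carboxylic acid | OC(=O)[C@@H]1[C@@H](CCO[Si](C)(C)C(C)(C)C)[C@@H]2C(C)=C[C@H]1C23OCCO3 | intermediate
14 | acyl imidazole of 13 | O=C(n1ccnc1)[C@@H]1[C@@H](CCO[Si](C)(C)C(C)(C)C)[C@@H]2C(C)=C[C@H]1C23OCCO3 | intermediate (not isolated)
15 | N-methoxy-N-methylamide of 13 | CON(C)C(=O)[C@@H]1[C@@H](CCO[Si](C)(C)C(C)(C)C)[C@@H]2C(C)=C[C@H]1C23OCCO3 | intermediate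
16 | secondary ozonide of 15 | CON(C)C(=O)[C@@H]1[C@@H](CCO[Si](C)(C)C(C)(C)C)[C@H]2C3(OCCO3)[C@@H]1C4OOC2(C)O4 | intermediate (not isolated)
17 | 1β-acetyl-3β-formyl-7aα-(2-TBSO-ethyl)-2,2-ethylenedioxycyclopentane-3aβ-carboxylic acid N-methoxy-N-methylamide | CON(C)C(=O)[C@@H]1[C@@H](CCO[Si](C)(C)C(C)(C)C)[C@H](C(C)=O)C2(OCCO2)[C@@H]1C=O | intermediate
18 | bis(p-toluenesulfonylhydrazone) of 17 | CON(C)C(=O)[C@@H]1[C@@H](CCO[Si](C)(C)C(C)(C)C)[C@H](C(C)=NNS(=O)(=O)c2ccc(C)cc2)C3(OCCO3)[C@@H]1C=NNS(=O)(=O)c4ccc(C)cc4 | intermediate (not isolated)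
19 | 1β-ethyl-3β-methyl-7aα-(2-TBSO-ethyl)-2,2-ethylenedioxycyclopentane-3aβ-carboxylic acid N-methoxy-N-methylamide | CON(C)C(=O)[C@@H]1[C@@H](CCO[Si](C)(C)C(C)(C)C)[C@H](CC)C2(OCCO2)[C@@H]1C | intermediate
20 | 3aβ-acetyl-1β-ethyl-3β-methyl-7aα-(2-TBSO-ethyl)-2,2-ethylenedioxycyclopentane | CC(=O)[C@@H]1[C@@H](CCO[Si](C)(C)C(C)(C)C)[C@H](CC)C2(OCCO2)[C@@H]1C | intermediate
21 | 1,4-dichlorobut-2-yne | ClCC#CCCl | starting material
22 | sodium buta-1,3-diyn-1-ide | [Na+].[C-]#CC#C | intermediate (not isolated)
23 | hexa-1,3-diyne | CCC#CC#C | intermediate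
24 | tertiary diynol: 2-[1β-ethyl-3β-methyl-7aα-(2-TBSO-ethyl)-2,2-ethylenedioxycyclopent-3aβ-yl]octa-3,5-diyn-2-ol | CCC#CC#C[C@@](C)(O)[C@@H]1[C@@H](CCO[Si](C)(C)C(C)(C)C)[C@H](CC)C2(OCCO2)[C@@H]1C | intermediate
25 | sodium alkenylalanate (five-membered O–Al–C6 ring) from 24 | [Na+].CCC#CC1=C[C@](C)([C@@H]2[C@@H](CCO[Si](C)(C)C(C)(C)C)[C@H](CC)C3(OCCO3)[C@@H]2C)O[Al-]1(OCCOC)OCCOC | intermediate (not isolated)
26 | (Z)-4-iodooct-3-en-5-yn-2-ol derivative of 24 | CCC#C/C(I)=C/[C@@](C)(O)[C@@H]1[C@@H](CCO[Si](C)(C)C(C)(C)C)[C@H](CC)C2(OCCO2)[C@@H]1C | intermediate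
27 | (E)-4-ethyloct-3-en-5-yn-2-ol derivative (ethyl cis to C4) | CCC#C/C(CC)=C/[C@@](C)(O)[C@@H]1[C@@H](CCO[Si](C)(C)C(C)(C)C)[C@H](CC)C2(OCCO2)[C@@H]1C | intermediate
28 | diol: desilylated 27 | CCC#C/C(CC)=C/[C@@](C)(O)[C@@H]1[C@@H](CCO)[C@H](CC)C2(OCCO2)[C@@H]1C | intermediate
29 | lactol (C8 hemiacetal) of 30 | CCC#C/C(CC)=C/[C@@]1(C)OC(O)C[C@H]2[C@H](CC)C3(OCCO3)[C@H](C)[C@H]12 | intermediate (not isolated)
30 | δ-lactone with 4β-methyl and 4α-[(E)-2-ethylhex-1-en-3-yn-1-yl] groups trans-fused to the ketal cyclopentane | CCC#C/C(CC)=C/[C@@]1(C)OC(=O)C[C@H]2[C@H](CC)C3(OCCO3)[C@H](C)[C@H]12 | intermediate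
31 | 7-ethyl lactone (C7 epimers) | CCC#C/C(CC)=C/[C@@]1(C)OC(=O)C(CC)[C@H]2[C@H](CC)C3(OCCO3)[C@H](C)[C@H]12 | intermediate
32 | trimethylsilyl ketene acetal of 31 | CCC#C/C(CC)=C/[C@@]1(C)OC(O[Si](C)(C)C)=C(CC)[C@H]2[C@H](CC)C3(OCCO3)[C@H](C)[C@H]12 | intermediate (not isolated)
33 | trimethylsilyl ester of 34 | CCC#C[C@@]1(CC)C=C(C)[C@@H]2[C@H]([C@H](CC)C3(OCCO3)[C@@H]2C)[C@@]1(CC)C(=O)O[Si](C)(C)C | intermediate (not isolated)
34 | 6β-(but-1-yn-1-yl)-1β,6α,7α-triethyl-3β,4-dimethyl-2,2-ethylenedioxy-2,3,3a,6,7,7a-hexahydro-1H-indene-7β-carboxylic acid | CCC#C[C@@]1(CC)C=C(C)[C@@H]2[C@H]([C@H](CC)C3(OCCO3)[C@@H]2C)[C@@]1(CC)C(=O)O | intermediate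
35 | (E)-(2-bromovinyl)benzene | Br/C=C/c1ccccc1 | starting material
36 | alkenylzirconocene chloride from 34 (zirconium on C2'; carboxylate also bound to zirconium) | CC/C(=C\[C@@]1(CC)C=C(C)[C@@H]2[C@H]([C@H](CC)C3(OCCO3)[C@@H]2C)[C@@]1(CC)C(=O)O[Zr](Cl)(C4C=CC=C4)C5C=CC=C5)[Zr](Cl)(C6C=CC=C6)C7C=CC=C7 | intermediate (not isolated)
37 | ketal of the 3β-methyl epimer of the target | CCC(/C=C/c1ccccc1)=C\[C@@]1(CC)C=C(C)[C@@H]2[C@H]([C@H](CC)C3(OCCO3)[C@@H]2C)[C@@]1(CC)C(=O)O | intermediate
38 | 3β-methyl epimer of the target | CCC(/C=C/c1ccccc1)=C\[C@@]1(CC)C=C(C)[C@@H]2[C@H]([C@H](CC)C(=O)[C@@H]2C)[C@@]1(CC)C(=O)O | intermediate (not isolated)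
39 | CNP0134269.1 | CCC(/C=C/c1ccccc1)=C\[C@@]1(CC)C=C(C)[C@@H]2[C@H]([C@H](CC)C(=O)[C@H]2C)[C@@]1(CC)C(=O)O | target

## Step count and risks

Total: 21 steps. Longest linear sequence: 18 steps (4 → 6 → 7 → 10 → 11 → 13 → 15 → 17 → 19 → 20 → 24 → 26 → 27 → 28 → 30 → 31 → 34 → 37 → 39). Side branches: steps 1–2 (diene) and step 12 (diyne).

**Step 6 (key step).** The most likely failure is loss of the diene before it is intercepted, by dimerisation or by Lewis-acid-induced opening of its ketal, because more than one equivalent of Et2AlCl is present. Erosion of regio- or endo-selectivity is a lesser concern. The fallback replaces auxiliary control and a stoichiometric Lewis acid by catalyst control. It sets out from acid 7, which is acylated onto oxazolidin-2-one by the method of step 5 to give 3-[(E)-5-(tert-butyldimethylsilyloxy)pent-2-enoyl]-1,3-oxazolidin-2-one F1. F1 and diene 3 are combined at −40 °C under 5–10 mol% of a cationic bis(oxazoline) complex of divalent copper, [Cu(tBu-box)](SbF6)2 (box = 2,2'-isopropylidenebis(4-tert-butyl-2-oxazoline)), in the ligand enantiomer that exposes the Cα-si face. This gives the achiral-imide endo cycloadduct F2, and cleavage with LiOH/H2O2 as in step 7 returns to the route at acid 13.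

**Step 19.** The sigmatropic shift may fail because the boat-like transition state has to join two fully substituted carbons while the trans-fused cyclopentane limits the twist of the lactone ring. The ketene acetal would then be lost by C-silylation or by ionisation of the tertiary allylic carboxylate. The fallback changes the order of bond formation. It sets out from the unsubstituted lactone 30, whose less crowded ketene acetal is rearranged under the conditions of step 19 to 6β-(but-1-yn-1-yl)-1β,6α-diethyl-3β,4-dimethyl-2,2-ethylenedioxy-2,3,3a,6,7,7a-hexahydro-1H-indene-7-carboxylic acid F3. The dianion of F3 (LiN(iPr)2, 2.2 equiv) is then ethylated with EtI. The electrophile is expected to enter axially, anti to the pseudoaxial butynyl group on C6, which returns to the route at acid 34.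

**Step 13.** The facial selectivity at C4 may be poor or reversed, since the two ring branches on C3a differ mainly by the cis methyl group on C3; enolisation of the ketone is a second loss channel. The fallback introduces the two C4 substituents in the opposite order, which inverts the result of a given facial preference. It sets out from amide 19, which is treated with lithiated 23 to give the alkynyl ketone 1-[1β-ethyl-3β-methyl-7aα-(2-TBSO-ethyl)-2,2-ethylenedioxycyclopent-3aβ-yl]hepta-2,4-diyn-1-one F4. Addition of MeMgBr in the presence of CeCl3 at −78 °C returns to the route at carbinol 24. If neither order is selective, only the epimer with the α-alkenyl group can reach the transition state of step 19, so the other can be removed at 30 or after rearrangement.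

**Step 10.** Condensation at the hindered methyl ketone may be incomplete, the cis-1,3 acetyl and formyl groups may close by aldol reaction before both hydrazones form, or C3 may epimerise through the ene-hydrazine. The fallback removes the oxygens by radical reduction instead of through diazenes. It sets out from keto aldehyde 17, which NaBH4 reduces to the diol 1β-(1-hydroxyethyl)-3β-(hydroxymethyl)-7aα-(2-TBSO-ethyl)-2,2-ethylenedioxycyclopentane-3aβ-carboxylic acid N-methoxy-N-methylamide F5. An Appel reaction (I2, PPh3, imidazole) converts F5 into the corresponding diiodide F6. Reduction of both C–I bonds with Bu3SnH and azobisisobutyronitrile in toluene at 80 °C returns to the route at amide 19.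

**Step 21.** During ketal hydrolysis, protonation of the diene (or of C4=C5) and capture of the cation by the carboxyl group may compete, and the C3 equilibrium may stop short of completion. The fallback frees and equilibrates the ketone before the diene exists and completes the side chain with a hydrometalation that tolerates a ketone. It sets out from acid 34, which is hydrolysed and equilibrated under the conditions of step 21 to 6β-(but-1-yn-1-yl)-1β,6α,7α-triethyl-3α,4-dimethyl-2-oxo-2,3,3a,6,7,7a-hexahydro-1H-indene-7β-carboxylic acid F7. Syn hydrostannation (Bu3SnH, Pd(PPh3)2Cl2, THF) puts tin on C2' and gives the (E)-alkenylstannane F8. Stille coupling of F8 with 35 (Pd(PPh3)4, CuI, DMF) returns to the route at the target 39.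

## Further compounds

F1 | step 6 | 3-[(E)-5-(tert-butyldimethylsilyloxy)pent-2-enoyl]-1,3-oxazolidin-2-one | O=C(/C=C/CCO[Si](C)(C)C(C)(C)C)N1CCOC1=O
F2 | step 6 | 3-{[3-exo-(2-TBSO-ethyl)-5-methyl-7,7-ethylenedioxybicyclo[2.2.1]hept-5-en-2-endo-yl]carbonyl}-1,3-oxazolidin-2-one | O=C(N1CCOC1=O)[C@@H]1[C@@H](CCO[Si](C)(C)C(C)(C)C)[C@@H]2C(C)=C[C@H]1C23OCCO3
F3 | step 19 | 6β-(but-1-yn-1-yl)-1β,6α-diethyl-3β,4-dimethyl-2,2-ethylenedioxy-2,3,3a,6,7,7a-hexahydro-1H-indene-7-carboxylic acid | CCC#C[C@@]1(CC)C=C(C)[C@@H]2[C@H]([C@H](CC)C3(OCCO3)[C@@H]2C)[C@H]1C(=O)O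
F4 | step 13 | 1-[1β-ethyl-3β-methyl-7aα-(2-TBSO-ethyl)-2,2-ethylenedioxycyclopent-3aβ-yl]hepta-2,4-diyn-1-one | CCC#CC#CC(=O)[C@@H]1[C@@H](CCO[Si](C)(C)C(C)(C)C)[C@H](CC)C2(OCCO2)[C@@H]1C
F5 | step 10 | 1β-(1-hydroxyethyl)-3β-(hydroxymethyl)-7aα-(2-TBSO-ethyl)-2,2-ethylenedioxycyclopentane-3aβ-carboxylic acid N-methoxy-N-methylamide | CON(C)C(=O)[C@@H]1[C@@H](CCO[Si](C)(C)C(C)(C)C)[C@H](C(C)O)C2(OCCO2)[C@@H]1CO
F6 | step 10 | 1β-(1-iodoethyl)-3β-(iodomethyl)-7aα-(2-TBSO-ethyl)-2,2-ethylenedioxycyclopentane-3aβ-carboxylic acid N-methoxy-N-methylamide | CON(C)C(=O)[C@@H]1[C@@H](CCO[Si](C)(C)C(C)(C)C)[C@H](C(C)I)C2(OCCO2)[C@@H]1CI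
F7 | step 21 | 6β-(but-1-yn-1-yl)-1β,6α,7α-triethyl-3α,4-dimethyl-2-oxo-2,3,3a,6,7,7a-hexahydro-1H-indene-7β-carboxylic acid | CCC#C[C@@]1(CC)C=C(C)[C@@H]2[C@H]([C@H](CC)C(=O)[C@H]2C)[C@@]1(CC)C(=O)O
F8 | step 21 | (E)-alkenylstannane of F7 (tributyltin on C2') | CC/C(=C\[C@@]1(CC)C=C(C)[C@@H]2[C@H]([C@H](CC)C(=O)[C@H]2C)[C@@]1(CC)C(=O)O)[Sn](CCCC)(CCCC)CCCC
A1 | alternative 1 | α-bromo cycloheptenone fused to the cyclopentanone (bromohydroazulenedione) | CCC#C[C@@]1(CC)C=C(C)[C@@H]2[C@H]([C@H](CC)C(=O)[C@H]2C)C(=O)[C@]1(Br)CC
A2 | alternative 1 | 2-oxohexahydroindene-7-carboxylic acid with a but-1-ynyl group on C6 | CCC#C[C@@]1(CC)C=C(C)[C@@H]2[C@H]([C@H](CC)C(=O)[C@H]2C)[C@@]1(CC)C(=O)O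
A3 | alternative 2 | (S)-4-(tert-butyldimethylsilyloxy)cyclopent-2-en-1-one | O=C1C=C[C@@H](O[Si](C)(C)C(C)(C)C)C1
A4 | alternative 2 | trans,trans-2-methyl-3-isopropenyl-4-(tert-butyldimethylsilyloxy)cyclopentanone | CC(=C)[C@@H]1[C@H](CC(=O)[C@H]1C)O[Si](C)(C)C(C)(C)C
A5 | alternative 3 | 2,3-diethylmaleic anhydride | CCC1=C(CC)C(=O)OC1=O
A6 | alternative 3 | buta-1,3-diene | C=CC=C
A7 | alternative 3 | meso cis-1,2-diethylcyclohex-4-ene-1,2-dicarboxylic anhydride | CC[C@]12CC=CC[C@@]1(CC)C(=O)OC2=O
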